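All runs are calculated from invented constants, noise included.

The trap on this board is to read a peak off one run and carry it to a flask with a different [reagent], as if that peak belonged to the starting material.

| setting | maple | alder | Friday's | Saturday's | Wednesday's | Tuesday's |
|---|---|---|---|---|---|---|
| starting material | 0.050 M | 0.050 M | 0.050 M | 0.050 M | 0.050 M | 0.050 M |
| reagent | 0.12 M | 0.50 M | 0.250 M | 0.250 M | 0.250 M | 0.250 M |
| temperature | 40 °C | 82 °C | 95 °C | 120 °C | 70 °C | 45 °C |
| remark | run made earlier | run made earlier |  |  |  |  |
| time |  |  | 25 h | 25 h | 25 h | 25 h |

- maple (time / h: target / %): 60.0: 27.8; 120: 18.7; 192: 11.3; 240: 8.5; 288: 6.2; 360: 3.6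
- alder (time / h: target / %): 4.00: 0.9; 6.00: 0; 12.0: 0.1; 20.0: 0; 30.0: 0; 50.0: 0

(each reading ± 0.3 percentage points)

- which flask leads in amount of target, in percent of the starting material charged ("all alike" within 1.5 percentage points) (Friday's / Saturday's / Wednesday's / Tuesday's / all alike)
- how much target is there at the end, in percent of the starting material charged: Friday's
- how much target is there at the end, in percent of the starting material charged: Saturday's
- how much target is there at the end, in percent of the starting material charged: Wednesday's
- how much target is there at the end, in percent of the starting material charged: Tuesday's

- what was read earlier has a scatter of 0.3 percentage points, one standard deviation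
- a reading or a percentage of target counts all its forms, free or not

Two of us read the maple run, and we agree on its tail. From 60.0 h to 360 h the target decays at 0.00681 h⁻¹, and that tail, run back to zero time, reads 41.8% of the charge.

The forecast treats this as a ceiling that travels from flask to flask, “the yield ceiling is roughly 40–45%”, and asks how much of it survives 25 h. It names Tuesday's as the leader, with 23% there, 0.3% in Wednesday's, 0% in Friday's and 0% in Saturday's.

My objection is that the rest of the maple charge went somewhere. I assume that a competing loss takes more reagent than the making of target does, so that the split moves with [reagent]. Freezing [reagent] at its charge, the maple run gives 11.6 L mol⁻¹. This is the split constant, the starting material lost elsewhere per part turned into target and per unit of [reagent], a selectivity factor.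

At Tuesday's 0.250 M it puts the ceiling at 25.7%, which is lower than the maple reading. For the decay I use the alder run, whose ceiling comes to 14.7%. Its rough reading of 0.9% at 4.00 h then gives 0.699 h⁻¹. Interpolating the logarithm of the decay constant in temperature gives 0.0118 h⁻¹ at 45 °C, so I commit to 19.1% for Tuesday's. On the hotter flasks I have no quarrel with the forecast.

The flasks give this: Tuesday's leads with 15.6%, Wednesday's holds 0.117%, Friday's 0% and Saturday's 0%. For Tuesday's, the forecast stands 7.4 percentage points too high and my figure 3.5 points too high.

    starting material + reagent → target (k = 20.0 L mol⁻¹ h⁻¹, Ea = 82.0 kJ mol⁻¹)
    starting material + 2 reagent → side product (k = 250 L² mol⁻² h⁻¹, Ea = 68.0 kJ mol⁻¹)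
    crystals ⇌ target, rate k3*(cs3 - [target]) while solid is left; crystals form when [target] > cs3 (solubility = 19.0 mM, k = 46.0 h⁻¹)
    target → over-reaction product (k = 0.220 h⁻¹, Ea = 104 kJ mol⁻¹)
    (constants at 70 °C)

The side product is the main reason for Tuesday's shortfall: with that path struck out the flask holds 88.3% instead of 15.6%. Taking away the over-reaction product, which is a part of the story, gives 21.2%. Now carry the split constant to Tuesday's flask with 0.062 M of reagent: it gives 0.719 parts lost per part made, a ceiling of 58.2% of what reacts. That flask holds 38.8% target, 10.1% over-reaction product and 28.4% side product, which is 0.581 parts lost per part made, the over-reaction product counted as made. So 63.3% of what reacted there became target, against 21.2% in Tuesday's itself, which differs from it in [reagent] alone: the ceiling did not travel.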